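If the J made in a flask is taken up again by Z, then J has a life, and in a flask rich in Z that life may be shorter than the run.

| setting | dusk | autumn | noon | summer | spring |
|---|---|---|---|---|---|
| X | 250 mM | 100 mM | 250 mM | 750 mM | 1200 mM |
| Z | 275 mM | 125 mM | 275 mM | 275 mM | 1400 mM |
| Q | 13.0 mM | 13.0 mM | 19.0 mM | 13.0 mM | 13.0 mM |
| time |  |  |  |  | 56 h |

| run | time / h | [J] / mM |
|---|---|---|
| dusk run | 2.5 | 6 |
| dusk run | 7.5 | 32 |
| dusk run | 14 | 49 |
| dusk run | 23 | 74 |
| dusk run | 33 | 104 |
| dusk run | 44 | 114 |
| dusk run | 56 | 145 |
| autumn run | 2.5 | 12 |
| autumn run | 7.5 | 26 |
| autumn run | 14 | 44 |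
| autumn run | 23 | 56 |
| autumn run | 33 | 75 |
| autumn run | 44 | 88 |
| autumn run | 56 | 89 |
| noon run | 2.5 | 22 |
| noon run | 7.5 | 54 |
| noon run | 14 | 104 |
| noon run | 23 | 148 |
| noon run | 33 | 188 |
| noon run | 44 | 205 |
| noon run | 56 | 201 |
| summer run | 2.5 | 2 |
| summer run | 7.5 | 11 |
| summer run | 14 | 22 |
| summer run | 23 | 23 |
| summer run | 33 | 40 |
| summer run | 44 | 49 |
| summer run | 56 | 52 |

(each reading ± 4 mM)

- Overall: X + Z -> J, with Q as catalyst.
- Constant volume, constant temperature.
- Readings of a species count what is bound in complexes too.
- "The second partner" is Z.
- An order is taken over about fifteen percent of the charge, up and down.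

- reaction order in [Z] at the outset, round the charge of the dusk run, defined at two percent of the X turned into J
- reaction order in [Q] at the outset, round the charge of the dusk run, defined at two percent of the X turned into J
- J in the spring run at 56 h, as a share of the X charged
- which of these the readings show (the second partner pairs with itself / an uncatalysed path runs beside / nothing beyond the main steps / the product reacts on with the second partner)

I reckon on that if. Mean rates up to 14 h give, as readings with their scatter, an order in X and one in Z:

order in X, summer against dusk: −0.729

order in Z, autumn against dusk: 0.984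

Treat the loss as a correction to the summer run, where 6.93% of the X has become J by the last reading. Take the order in Z as one and mean c_J as half that reading:

early rate: 1.57 mM h⁻¹

mean c_Z: 249 mM

J expected without loss: 79.7 mM

J missing: 27.7 mM

life of J in summer, mean c_J × time / J missing: 52.6 h

On that if, the life of J scales as one over c_Z. At the spring charge that gives 9.36 h, the mean time a J lasts among Z. The early rate of the spring run comes from the summer rate and the two orders:

5.53 mM h⁻¹

The spring run then stands on this ladder:

life of J: 9.36 h

length of the run: 56 h

time to turn the X at the early rate: 217 h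

The life of J in the spring run is shorter than the run, and the run is shorter than the turning of the X. So c_J should level off early, in a pseudo-first-order loss, while making goes on at nearly its early rate. In this quasi-steady state the spring flask holds one life's worth of making:

c_J = rate × life = 51.7 mM, or 4.31% of the X

The forecast gave 0.95 for the order in Z, 2 for the order in Q and 8.5% for the spring run, and it chose the second partner pairs with itself, writing of “Z exhaustion by a second-order self-reaction”. My share is lower than the forecast's.

The flask gives 0.93 and 2.1 for the orders, 4.53% for the spring run, and the product reacts on with the second partner.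

    Q + X ⇌ QX, settled at all times (33.60 M⁻¹)
    Q + Z ⇌ QZ, settled at all times (1.390 M⁻¹)
    QX + QZ → J + 2 Q (680.4 M⁻¹ h⁻¹)
    J + Z → E (0.07668 M⁻¹ h⁻¹)

The spring run's J is held down by the conversion of J and Z into E. The same spring charge without that step stores 23.0% of the X as J, against 4.53% with it. That simulated run made J at a mean 4.92 mM h⁻¹. Multiplied by the life of 9.36 h, this gives 46.1 mM for the spring flask, which holds 54.4 mM.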